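The starting complex is dosed over 40 s into the incoming ligand, and you want to know when the flask, which is Thursday's run, holds most complex with one exchanged, and how much.

all flasks: incoming ligand 0.0504 M
- Thursday's: starting complex 0.072 M (fed, over 40 s); the very flask that is asked about, followed so far; the fed solution adds 1.0 times the starting volume
- Wednesday's: starting complex 0.048 M (fed, over 40 s); run made earlier; the fed solution adds 1.0 times the starting volume
- flask: starting complex 0.072 M (fed, over 40 s); the fed solution adds 1.0 times the starting volume; time 1.0 h

| run | time / min | complex with one exchanged / % | starting complex / % |
|---|---|---|---|
| Thursday's | 0.250 | 4.1 | 31.9 |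
| Thursday's | 0.833 | 12.8 | 68.5 |
| Thursday's | 2.50 | 6.6 | 44.6 |
| Thursday's | 8.00 | 2.0 | 30.3 |
| Thursday's | 25.0 | 0.7 | 21.0 |
| Wednesday's | 0.250 | 4.2 | 32.0 |
| Wednesday's | 0.833 | 15.3 | 66.7 |
| Wednesday's | 2.50 | 9.5 | 39.3 |
| Wednesday's | 8.00 | 3.1 | 25.1 |
| Wednesday's | 25.0 | 1.8 | 15.1 |

(readings scatter by 0.3 percentage points)

- charges are per starting volume, the dose included; the dosed solution carries all of it
- the numbers in the tables scatter with a standard deviation of 0.3 percentage points
- percentages count the whole charge, also what has not yet gone in

* time, not beyond 1.0 h, at which the flask holds most complex with one exchanged, in min
* the amount of complex with one exchanged, in percent of the starting complex charged, at that time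

Build the flask one process at a time, counting in fractions of the charge. With the main step alone, the complex with one exchanged would hold what the starting complex has lost. In Thursday's run at 0.833 min, after the feed has ended, that is 31.5 %, yet the reading is 12.8 %, so something consumes it.

Now let the incoming ligand consume it, and use the steady-state approximation, making equal to consuming. The ligand then cancels, and at a like fraction of starting complex the peak fraction should not depend on the charges. But at that time Wednesday's run reads 15.3 %, with similar starting complex (66.7 % against 68.5 %).

So let the starting complex consume it as well. At a like fraction of starting complex, the reciprocal of the peak fraction then rises in a straight line with the charge ratio, starting complex charged over incoming ligand charged, if the ratio present follows the ratio charged. Taking the scattered readings at 0.833 min in the two runs as their peaks, you read the brake as 2.68: the rise of the reciprocal peak fraction per unit of charge ratio.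

Thursday's neighbouring readings, at 0.250 min and 2.50 min, are lower, so you commit to a peak near 0.833 min of about 12.8 %, as read. The forecast gives 0.8 min and 13 %, saying of this short-lived complex: “It therefore follows production closely”.

The flask peaks at 0.886 min with 13.1 %, while 67.0 % of the charge is still starting complex.

    starting complex + incoming ligand ⇌ leaving ligand + complex with one exchanged (K = 0.920, k = 0.570 M⁻¹ s⁻¹)
    starting complex + complex with one exchanged → side product (k = 0.580 M⁻¹ s⁻¹)
    complex with one exchanged + incoming ligand ⇌ leaving ligand + complex with two exchanged (K = 120, k = 1.10 M⁻¹ s⁻¹)
    complex with two exchanged + incoming ligand ⇌ leaving ligand + complex with three exchanged (K = 0.570, k = 0.130 M⁻¹ s⁻¹)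

By this reckoning, the brake times the charge ratio comes to 50.1 % of the reciprocal peak fraction of this flask. Now change the ligand: the neighbouring flask with 0.013 M of incoming ligand has a charge ratio of 5.54, so the straight line drawn from this flask's peak with the brake gives 5.36 %, and that neighbouring flask peaks at 5.46 %.

The readings were generated by integration for substances that don't exist; the scatter is artificial.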